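Slowness is not what the winter run shows you as you take over these flasks: c(Z) reads 53.2 % at 60.0 s and 53.7 % at 90.0 s, a stop rather than a crawl, while c(L) still falls from 32.5 % to 29.7 % and part of the charge stands in neither.

| flask | L | J | remark | time |
|---|---|---|---|---|
| winter | 1 M | 1.1 equiv | run made earlier |  |
| dawn | 1 M | 2.1 equiv | run made earlier |  |
| birch | 1.0 M | 1.50 equiv |  | 3.0 min |
| ash | 1.0 M | 1.00 equiv |  | 3.0 min |

| run | time / s | L / % | Z / % |
|---|---|---|---|
| winter | 10.0 | 56.6 | 38.3 |
| winter | 25.0 | 42.3 | 48.9 |
| winter | 40.0 | 36.4 | 52.0 |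
| winter | 60.0 | 32.5 | 53.2 |
| winter | 90.0 | 29.7 | 53.7 |
| dawn | 20.0 | 17.0 | 72.4 |
| dawn | 40.0 | 8.9 | 77.7 |
| dawn | 50.0 | 6.6 | 77.6 |
| dawn | 80.0 | 3.8 | 77.4 |
| dawn | 90.0 | 3.9 | 76.6 |

(scatter of a reading: 0.5 percentage points)

- part of the L that has reacted at the end, birch
- part of the L that has reacted at the end, ash
- what raising the equivalents of J from its lowest to its highest value here does to the part of the L that has reacted (changes below 5 percentage points count as none) (no change / it falls / it rises)

I take J as the limiting reagent in winter. That run gives 2.05 equiv of J charged per Z standing once Z has stopped; I call this the J price. I do not read it from dawn, where c(L) is down to 3.9 % at 90.0 s, less than in winter, so little L remains to make Z.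

By this price, ash should stop at c(Z) = 48.8 % and birch at 73.2 %. Winter leaves 64.1 % of what is not Z as L. If that split holds, the L reacted is 67.2 % in ash and 82.8 % in birch, a rise of 16 percentage points. Both flasks run 3.0 min, longer than the last winter reading, and c(L) was still falling there, so I expect somewhat more reacted in each. By this price, c(Z) follows the J charge, so do not touch a J charge unless you mean to move c(Z).

The forecast, higher than mine for birch, gives 86.5 % for birch and 66 % for ash, and for the part reacted as J goes up, it rises: "Three minutes is essentially the end, so the part reacted rises with J."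

The flasks give 86.1 % in birch and 73.0 % in ash; it rises, by 13 points.

    L ⇌ E (K = 0.900, k = 0.00562 /s)
    J + Z → G (k = 0.00651 /M/s)
    J + Q ⇌ X, settled at all times (K = 1300 /M)
    L + J → Q + Z (k = 0.0891 /M/s)

In ash at 3.00 min, c(Z) is 50.6 % against my 48.8 %, with J down to 0.493 % of its charge. My 67.2 % falls short of 73.0 %: c(L) there is 27.0 %, not the 32.8 % of the winter split, and E holds 20.6 %. The neighbour of birch, charged with 0.900 equiv of J, is priced at 43.9 %; its c(Z) at 3.00 min is 46.2 %, with J at 0.48 % of its charge.

All runs come from a simulation from invented constants, noise included.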